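**Plan**
- **Cuts:** first the two O–Si bonds (O7, O4'). Then C4a–C4 and C3–C4 together, which opens ring C and sets C4 free as carbon monoxide. Then O1–C2, which separates a ring-A iodophenol from a ring-B styrylboron reagent.
- **Enabling feature:** C4 is a ketone carbon held between C4a of ring A and C3 of ring C. C3 is the β-carbon of the enol ether O1–C2=C3, so an aroyl electrophile made at C4a from CO has its carbon nucleophile within reach of a six-membered closure.
- **Forward, fragments:** rings A and B are bought as 3-methoxy-2-methylphenol and syringaldehyde. Ring A receives O1 by C–H borylation/oxidation and iodine at C4a by directed lithiation. Ring B is extended by one carbon (C2) to an E-alkenylboronic acid.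
- **Forward, assembly:** copper joins O1 to C2, the carbonylation closes ring C (the only ring made), and one fluoride treatment frees both phenols.
- **Stereochemistry:** the target has no stereocentre. The only stereo-element on the way, the E enol-ether double bond, comes from the boron-Wittig step and is consumed in the ring closure.

Key step: step 10

Remark: the target SMILES holds no stereocentre and no stereogenic double bond, so the compound is achiral and no enantiocontrol is needed. Isoflavone numbering (O1, C2, C3, C4, C4a, C5–C8, C8a, ring B primed) is used for all intermediates.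

Step 1
Reactants: 1 3-methoxy-2-methylphenol
Product: 2 triisopropyl(3-methoxy-2-methylphenoxy)silane
Conditions: TIPSCl, imidazole, DMF, rt
Reagents that add atoms: chlorotriisopropylsilane, CC(C)[Si](Cl)(C(C)C)C(C)C
Why: Routine imidazole-mediated O-silylation of a phenol; the bulky TIPS ether should tolerate the iridium, organolithium and mild-acid steps that follow and later screens its own ortho position.

Step 2
Reactants: 2 triisopropyl(3-methoxy-2-methylphenoxy)silane
Product: 4 3-methoxy-4-methyl-5-(triisopropylsilyloxy)phenol, via aryl pinacol boronate 3 (not isolated)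
Conditions: [Ir(OMe)(cod)]2 (1.5 mol %), dtbpy (3 mol %), B2pin2, THF, 80 °C; then Oxone, acetone/H2O, rt, 10 min
Reagents that add atoms: bis(pinacolato)diboron, CC1(C)OB(OC1(C)C)B1OC(C)(C)C(C)(C)O1 (boryl group of 3); potassium peroxymonosulfate (Oxone), [K+].[O-]S(=O)(=O)OO (phenol oxygen of 4)
Why: Sterically controlled iridium-catalysed C–H borylation (Hartwig–Miyaura type) of a 1,2,3-trisubstituted arene goes to the one C–H without an ortho neighbour (future C8a), and brief Oxone oxidation of the crude boronate in the same flask is an established one-pot route to phenols that a TIPS ether should outlast.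

Step 3
Reactants: 4 3-methoxy-4-methyl-5-(triisopropylsilyloxy)phenol
Product: 5 triisopropyl[3-methoxy-5-(methoxymethoxy)-2-methylphenoxy]silane
Conditions: MOMCl, iPr2NEt, CH2Cl2, 0 °C → rt
Reagents that add atoms: chloromethyl methyl ether, COCCl
Why: Standard O-alkylation of a phenol with MOMCl and a hindered amine installs the acetal that serves as the strong directing group of the next step.

Step 4
Reactants: 5 triisopropyl[3-methoxy-5-(methoxymethoxy)-2-methylphenoxy]silane
Product: 7 [4-iodo-3-methoxy-5-(methoxymethoxy)-2-methylphenoxy]triisopropylsilane, via aryllithium 6 (not isolated)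
Conditions: n-BuLi, THF, −20 → 0 °C; then I2, THF, −78 °C
Reagents that add atoms: n-butyllithium, [Li]CCCC (lithium of 6); iodine, II
Why: Directed ortho-metalation: the C–H between OMOM and OMe (future C4a) is activated by both oxygen groups, the other ortho site is screened by the non-coordinating TIPS ether, and iodine traps the aryllithium at that carbon.

Step 5
Reactants: 7 [4-iodo-3-methoxy-5-(methoxymethoxy)-2-methylphenoxy]triisopropylsilane
Product: 8 2-iodo-3-methoxy-4-methyl-5-(triisopropylsilyloxy)phenol
Conditions: HCl (1.25 M in MeOH), THF, 40 °C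
Reagents that add atoms: none
Why: Acid-catalysed transacetalisation of a phenolic MOM ether in methanol is fast under mild conditions, which the aryl TIPS ether and the aryl iodide should survive.

Step 6
Reactants: 9 syringaldehyde (4-hydroxy-3,5-dimethoxybenzaldehyde)
Product: 10 3,5-dimethoxy-4-(triisopropylsilyloxy)benzaldehyde
Conditions: TIPSCl, imidazole, DMAP (cat.), DMF, rt → 40 °C
Reagents that add atoms: chlorotriisopropylsilane, CC(C)[Si](Cl)(C(C)C)C(C)C
Why: Imidazole/DMAP-mediated silylation of the acidic, doubly flanked phenol; the same group as on O7 is chosen so that one fluoride step unmasks both phenols at the end.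

Step 7
Reactants: 10 3,5-dimethoxy-4-(triisopropylsilyloxy)benzaldehyde; 11 bis(pinacolato)diborylmethane
Product: 13 (E)-2-[3,5-dimethoxy-4-(triisopropylsilyloxy)styryl]-4,4,5,5-tetramethyl-1,3,2-dioxaborolane, via lithiated diborylmethane 12 (not isolated)
Conditions: 11, LiTMP, THF, 0 °C; then 10, −78 °C → rt
Reagents that add atoms: lithium 2,2,6,6-tetramethylpiperidide, [Li]N1C(C)(C)CCCC1(C)C (lithium of 12); the CH–Bpin unit comes from reactant 11, CC1(C)OB(CB2OC(C)(C)C(C)(C)O2)OC1(C)C
Why: Boron-Wittig olefination: the α,α-diboryl carbanion adds to the aldehyde and syn B–O elimination should give the E-alkenyl boronate, adding the carbon that becomes C2.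

Step 8
Reactants: 13 (E)-2-[3,5-dimethoxy-4-(triisopropylsilyloxy)styryl]-4,4,5,5-tetramethyl-1,3,2-dioxaborolane
Product: 14 (E)-[3,5-dimethoxy-4-(triisopropylsilyloxy)styryl]boronic acid
Conditions: NaIO4, NH4OAc, acetone/H2O, rt
Reagents that add atoms: water, O
Why: Periodate cleavage of the pinacol released in the hydrolysis equilibrium is a standard way from pinacol boronates to free boronic acids, which transfer better to copper; alkene and silyl ether are inert to periodate alone.

Step 9
Reactants: 8 2-iodo-3-methoxy-4-methyl-5-(triisopropylsilyloxy)phenol; 14 (E)-[3,5-dimethoxy-4-(triisopropylsilyloxy)styryl]boronic acid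
Product: 15 (E)-2-iodo-3-methoxy-4-methyl-5-(triisopropylsilyloxy)phenyl 3,5-dimethoxy-4-(triisopropylsilyloxy)styryl ether
Conditions: Cu(OAc)2 (2 equiv), pyridine, 4 Å MS, CH2Cl2, dry air, rt
Reagents that add atoms: none
Why: Chan–Lam oxidative C–O coupling of phenols with alkenylboronic acids is known to give aryl alkenyl ethers with retention of alkene geometry, and copper(II) at room temperature leaves the C–I bond alone.

Step 10
Reactants: 15 (E)-2-iodo-3-methoxy-4-methyl-5-(triisopropylsilyloxy)phenyl 3,5-dimethoxy-4-(triisopropylsilyloxy)styryl ether; 16 carbon monoxide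
Product: 18 3-[3,5-dimethoxy-4-(triisopropylsilyloxy)phenyl]-5-methoxy-6-methyl-7-(triisopropylsilyloxy)-4H-chromen-4-one, via aroyl chloride 17 (not isolated)
Conditions: Pd(PtBu3)2 (10 mol %), Bu4NCl (1.5 equiv), 2,4,6-collidine (2 equiv), CO (10 atm), PhMe/MeCN, 100 °C
Reagents that add atoms: tetrabutylammonium chloride, CCCC[N+](CCCC)(CCCC)CCCC.[Cl-] (chlorine of 17); the C4 carbonyl comes from reactant 16, carbon monoxide, [C-]#[O+]
Why: Proposed new method: Pd(0) carrying PtBu3 should undergo oxidative addition at the C4a–I bond of 15 and migratory CO insertion, after which halide exchange with Bu4NCl and the steric pressure of the phosphine under CO drive reductive elimination of aroyl chloride 17, so that the acyl carbon leaves the metal before it meets the alkene. In 17 the carbonyl group is twisted out of the ring plane by its two ortho oxygen substituents and ionises easily toward an acylium ion; C3, made nucleophilic by donation from O1 through C2=C3, bonds to this carbon, and collidine takes the proton from C3 of the O1-stabilised C2 cation to restore the double bond. The nearest known reaction types are the Pd/PtBu3-catalysed carbonylation of aryl iodides to aroyl halides that acylate pyrroles, indoles and similar C–H nucleophiles in the same pot, the β-acylation of vinyl ethers with acid chlorides, and the carbonylative annulation of 2-iodophenols with alkynes to chromones; their union on a tethered aryl styryl ether is untested. Ring C closes 6-endo with respect to C2=C3 and exo with respect to the acyl C=O, the equivalent of a favoured 6-(enolendo)-exo-trig closure, and both C4a–C4 and C3–C4 are made here; no stereocentre is created and the alkene geometry of 15 is lost, so E and Z isomers would converge. The selectivity required is acylation at C3 instead of 5-exo carbopalladation at C2 (which would end in an aurone) or CO-free Heck closure: neutral halide-bound palladium without silver salts, 10 atm of CO and a hindered 1,2-disubstituted alkene keep the olefin out of the coordination sphere. On the substrate side O1 fixes the polarity of the alkene, and the 4'-OTIPS group, forced out of the ring-B plane by its two flanking methoxy groups, denies ring B the donor strength needed to stabilise the rival benzylic cation at C3.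

Step 11
Reactants: 18 3-[3,5-dimethoxy-4-(triisopropylsilyloxy)phenyl]-5-methoxy-6-methyl-7-(triisopropylsilyloxy)-4H-chromen-4-one
Product: 19 7-hydroxy-3-(4-hydroxy-3,5-dimethoxyphenyl)-5-methoxy-6-methyl-4H-chromen-4-one (CNP0425497.0)
Conditions: TBAF (2.5 equiv), AcOH (2.5 equiv), THF, 0 °C → rt
Reagents that add atoms: none
Why: Fluoride-induced cleavage of both aryl silyl ethers in one operation; buffering with acetic acid keeps the base-sensitive pyranone from ring opening.

**Compound list**
1 | 3-methoxy-2-methylphenol | COc1cccc(O)c1C | starting material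
2 | triisopropyl(3-methoxy-2-methylphenoxy)silane | COc1cccc(O[Si](C(C)C)(C(C)C)C(C)C)c1C | intermediate
3 | 2-[3-methoxy-4-methyl-5-(triisopropylsilyloxy)phenyl]-4,4,5,5-tetramethyl-1,3,2-dioxaborolane (not isolated) | COc1cc(B2OC(C)(C)C(C)(C)O2)cc(O[Si](C(C)C)(C(C)C)C(C)C)c1C | intermediate
4 | 3-methoxy-4-methyl-5-(triisopropylsilyloxy)phenol | COc1cc(O)cc(O[Si](C(C)C)(C(C)C)C(C)C)c1C | intermediate
5 | triisopropyl[3-methoxy-5-(methoxymethoxy)-2-methylphenoxy]silane | COCOc1cc(OC)c(C)c(O[Si](C(C)C)(C(C)C)C(C)C)c1 | intermediate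
6 | [2-methoxy-6-(methoxymethoxy)-3-methyl-4-(triisopropylsilyloxy)phenyl]lithium (not isolated) | [Li]c1c(OCOC)cc(O[Si](C(C)C)(C(C)C)C(C)C)c(C)c1OC | intermediate
7 | [4-iodo-3-methoxy-5-(methoxymethoxy)-2-methylphenoxy]triisopropylsilane | COCOc1cc(O[Si](C(C)C)(C(C)C)C(C)C)c(C)c(OC)c1I | intermediate
8 | 2-iodo-3-methoxy-4-methyl-5-(triisopropylsilyloxy)phenol | COc1c(I)c(O)cc(O[Si](C(C)C)(C(C)C)C(C)C)c1C | intermediate
9 | syringaldehyde | COc1cc(C=O)cc(OC)c1O | starting material
10 | 3,5-dimethoxy-4-(triisopropylsilyloxy)benzaldehyde | COc1cc(C=O)cc(OC)c1O[Si](C(C)C)(C(C)C)C(C)C | intermediate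
11 | bis(pinacolato)diborylmethane | CC1(C)OB(CB2OC(C)(C)C(C)(C)O2)OC1(C)C | starting material
12 | [bis(4,4,5,5-tetramethyl-1,3,2-dioxaborolan-2-yl)methyl]lithium (not isolated) | [Li]C(B1OC(C)(C)C(C)(C)O1)B1OC(C)(C)C(C)(C)O1 | intermediate
13 | (E)-2-[3,5-dimethoxy-4-(triisopropylsilyloxy)styryl]-4,4,5,5-tetramethyl-1,3,2-dioxaborolane | COc1cc(/C=C/B2OC(C)(C)C(C)(C)O2)cc(OC)c1O[Si](C(C)C)(C(C)C)C(C)C | intermediate
14 | (E)-[3,5-dimethoxy-4-(triisopropylsilyloxy)styryl]boronic acid | COc1cc(/C=C/B(O)O)cc(OC)c1O[Si](C(C)C)(C(C)C)C(C)C | intermediate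
15 | (E)-2-iodo-3-methoxy-4-methyl-5-(triisopropylsilyloxy)phenyl 3,5-dimethoxy-4-(triisopropylsilyloxy)styryl ether | COc1cc(/C=C/Oc2cc(O[Si](C(C)C)(C(C)C)C(C)C)c(C)c(OC)c2I)cc(OC)c1O[Si](C(C)C)(C(C)C)C(C)C | intermediate
16 | carbon monoxide | [C-]#[O+] | starting material
17 | 6-{(E)-[3,5-dimethoxy-4-(triisopropylsilyloxy)styryl]oxy}-2-methoxy-3-methyl-4-(triisopropylsilyloxy)benzoyl chloride (not isolated) | COc1cc(/C=C/Oc2cc(O[Si](C(C)C)(C(C)C)C(C)C)c(C)c(OC)c2C(=O)Cl)cc(OC)c1O[Si](C(C)C)(C(C)C)C(C)C | intermediate
18 | 3-[3,5-dimethoxy-4-(triisopropylsilyloxy)phenyl]-5-methoxy-6-methyl-7-(triisopropylsilyloxy)-4H-chromen-4-one | COc1cc(-c2coc3cc(O[Si](C(C)C)(C(C)C)C(C)C)c(C)c(OC)c3c2=O)cc(OC)c1O[Si](C(C)C)(C(C)C)C(C)C | intermediate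
19 | 7-hydroxy-3-(4-hydroxy-3,5-dimethoxyphenyl)-5-methoxy-6-methyl-4H-chromen-4-one | COc1cc(-c2coc3cc(O)c(C)c(OC)c3c2=O)cc(OC)c1O | target

Total step count: 11
Longest linear sequence: 8 steps (1–5, 9, 10, 11) from 3-methoxy-2-methylphenol

**Steps most likely to fail**

**Step 10 (new method).**
- *What may go wrong:*
  - The acyl group may stay on palladium and insert into the tethered alkene in the 5-exo sense.
  - Oxidative addition at the doubly flanked C–I bond may be too slow.
  - Palladium may close onto the alkene before CO is taken up.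
  - The aroyl chloride may be too mild an electrophile, so that the enol ether degrades first.
- *Fallback:* ring C is built first and ring B attached last, with known reactions only. It sets out from 5.
  - Lithiation as in step 4 and trapping of 6 with N-methoxy-N-methylacetamide should give 1-[2-methoxy-6-(methoxymethoxy)-3-methyl-4-(triisopropylsilyloxy)phenyl]ethan-1-one F1.
  - HCl in MeOH frees 1-[6-hydroxy-2-methoxy-3-methyl-4-(triisopropylsilyloxy)phenyl]ethan-1-one F2.
  - Heating with DMF dimethyl acetal gives the enaminone (E)-3-(dimethylamino)-1-[6-hydroxy-2-methoxy-3-methyl-4-(triisopropylsilyloxy)phenyl]prop-2-en-1-one F3.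
  - Iodine in CHCl3 at rt iodinates and cyclises it, with loss of dimethylamine, to 3-iodo-5-methoxy-6-methyl-7-(triisopropylsilyloxy)-4H-chromen-4-one F4.
  - In parallel, commercial 2,6-dimethoxyphenol is silylated (TIPSCl, imidazole) to (2,6-dimethoxyphenoxy)triisopropylsilane F5. This is borylated at its only unflanked C–H ([Ir(OMe)(cod)]2, dtbpy, B2pin2) to 2-[3,5-dimethoxy-4-(triisopropylsilyloxy)phenyl]-4,4,5,5-tetramethyl-1,3,2-dioxaborolane F6.
  - Suzuki–Miyaura coupling of F4 with F6 (Pd(dppf)Cl2, K3PO4, dioxane/H2O, 60 °C) comes back to the route at 18.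

**Step 9.**
- *What may go wrong:*
  - Protodeboronation or oxidative dimerisation of the electron-rich styrylboronic acid may outrun transfer to the hindered ortho-iodophenoxide.
  - Copper(II)/air may oxidise the electron-rich phenol.
- *Fallback:* alkylation, reduction and elimination replace the oxidative coupling. It sets out from 8.
  - Commercial acetosyringone is silylated (TIPSCl, imidazole) to 1-[3,5-dimethoxy-4-(triisopropylsilyloxy)phenyl]ethan-1-one F7.
  - α-Bromination with PhNMe3Br3 in THF gives 2-bromo-1-[3,5-dimethoxy-4-(triisopropylsilyloxy)phenyl]ethan-1-one F8.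
  - Phenol 8 is alkylated with F8 (K2CO3, acetone, rt) to 1-[3,5-dimethoxy-4-(triisopropylsilyloxy)phenyl]-2-[2-iodo-3-methoxy-4-methyl-5-(triisopropylsilyloxy)phenoxy]ethan-1-one F9.
  - NaBH4 gives racemic 1-[3,5-dimethoxy-4-(triisopropylsilyloxy)phenyl]-2-[2-iodo-3-methoxy-4-methyl-5-(triisopropylsilyloxy)phenoxy]ethan-1-ol F10.
  - MsCl/Et3N gives the racemic benzylic methanesulfonate of that alcohol F11.
  - DBU in the same flask eliminates it to the conjugated enol ether, which returns to the route at 15. Either alkene geometry would serve step 10.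

**Step 4.**
- *What may go wrong:*
  - Deprotonation may occur at the ring methyl group.
  - Deprotonation may occur next to the silyl ether, followed by O→C silyl migration.
  - Metalation may be incomplete.
- *Fallback:* electrophilic substitution replaces deprotonation. It sets out from phenol 4.
  - With NIS in MeCN at −20 °C the para position is blocked by the methyl group.
  - Of the two ortho positions, the one beside OTIPS is screened, so iodination should favour the carbon between OH and OMe.
  - This returns to the route at 8, bypasses steps 3–5 and makes no new compound.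

Further compounds
F1 | step 10 | 1-[2-methoxy-6-(methoxymethoxy)-3-methyl-4-(triisopropylsilyloxy)phenyl]ethan-1-one | COCOc1cc(O[Si](C(C)C)(C(C)C)C(C)C)c(C)c(OC)c1C(C)=O
F2 | step 10 | 1-[6-hydroxy-2-methoxy-3-methyl-4-(triisopropylsilyloxy)phenyl]ethan-1-one | COc1c(C(C)=O)c(O)cc(O[Si](C(C)C)(C(C)C)C(C)C)c1C
F3 | step 10 | (E)-3-(dimethylamino)-1-[6-hydroxy-2-methoxy-3-methyl-4-(triisopropylsilyloxy)phenyl]prop-2-en-1-one | COc1c(C(=O)/C=C/N(C)C)c(O)cc(O[Si](C(C)C)(C(C)C)C(C)C)c1C
F4 | step 10 | 3-iodo-5-methoxy-6-methyl-7-(triisopropylsilyloxy)-4H-chromen-4-one | COc1c(C)c(O[Si](C(C)C)(C(C)C)C(C)C)cc2occ(I)c(=O)c12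
F5 | step 10 | (2,6-dimethoxyphenoxy)triisopropylsilane | COc1cccc(OC)c1O[Si](C(C)C)(C(C)C)C(C)C
F6 | step 10 | 2-[3,5-dimethoxy-4-(triisopropylsilyloxy)phenyl]-4,4,5,5-tetramethyl-1,3,2-dioxaborolane | COc1cc(B2OC(C)(C)C(C)(C)O2)cc(OC)c1O[Si](C(C)C)(C(C)C)C(C)C
F7 | step 9 | 1-[3,5-dimethoxy-4-(triisopropylsilyloxy)phenyl]ethan-1-one | COc1cc(C(C)=O)cc(OC)c1O[Si](C(C)C)(C(C)C)C(C)C
F8 | step 9 | 2-bromo-1-[3,5-dimethoxy-4-(triisopropylsilyloxy)phenyl]ethan-1-one | COc1cc(C(=O)CBr)cc(OC)c1O[Si](C(C)C)(C(C)C)C(C)C
F9 | step 9 | 1-[3,5-dimethoxy-4-(triisopropylsilyloxy)phenyl]-2-[2-iodo-3-methoxy-4-methyl-5-(triisopropylsilyloxy)phenoxy]ethan-1-one | COc1cc(C(=O)COc2cc(O[Si](C(C)C)(C(C)C)C(C)C)c(C)c(OC)c2I)cc(OC)c1O[Si](C(C)C)(C(C)C)C(C)C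
F10 | step 9 | racemic 1-[3,5-dimethoxy-4-(triisopropylsilyloxy)phenyl]-2-[2-iodo-3-methoxy-4-methyl-5-(triisopropylsilyloxy)phenoxy]ethan-1-ol | COc1cc(C(O)COc2cc(O[Si](C(C)C)(C(C)C)C(C)C)c(C)c(OC)c2I)cc(OC)c1O[Si](C(C)C)(C(C)C)C(C)C
F11 | step 9 | racemic 1-[3,5-dimethoxy-4-(triisopropylsilyloxy)phenyl]-2-[2-iodo-3-methoxy-4-methyl-5-(triisopropylsilyloxy)phenoxy]ethyl methanesulfonate | COc1cc(C(COc2cc(O[Si](C(C)C)(C(C)C)C(C)C)c(C)c(OC)c2I)OS(C)(=O)=O)cc(OC)c1O[Si](C(C)C)(C(C)C)C(C)C
F0 | step 4 | none | none
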